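(The constants used here come from no measurement; the run is a simulation.)

0.126 M h⁻¹ is what the gas phase feeds into liquid that holds no dissolved gas.

    gas phase ⇌ dissolved gas, rate k1*(csat - [dissolved gas]) (k1 = 0.632 h⁻¹, csat = 200 mM)
    starting material + dissolved gas → target (k2 = 0.393 L mol⁻¹ h⁻¹, Ea2 = 76.0 kJ mol⁻¹)
    target ⇌ isomer of the product (K3 = 0.143, k3 = 0.0199 h⁻¹, Ea3 = 106 kJ mol⁻¹, ΔH3 = −34.0 kJ mol⁻¹)
    (constants at 40 °C)

| flask | starting material | gas phase | temperature | time |
|---|---|---|---|---|
| teal | 1.4 M | 200 mM (held) | 40 °C | 4.0 h |
| violet | 1.4 M | 200 mM (held) | 48 °C | 4.0 h |
| red | 1.4 M | 200 mM (held) | 56 °C | 4.0 h |

- which of these there is most of at the end, counted by the starting material in it, teal (target / starting material / isomer of the product)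
- which of these there is most of at the end, counted by the starting material in it, violet (target / starting material / isomer of the product)
- which of these there is most of at the end, counted by the starting material in it, red (target / starting material / isomer of the product)
- final amount of the leader among these, as a percentage of the starting material charged, in teal
- final amount of the leader among these, as a percentage of the starting material charged, in violet
- final amount of the leader among these, as a percentage of the starting material charged, in red

- at the start none of the gas is dissolved
- the list of constants is for 40 °C, to be carried to other temperatures by the activation energies and enthalpies

Follow one molecule of dissolved gas. It has two exits: capture by starting material, at the step's rate constant times c(starting material), or escape to the gas phase, at the transfer coefficient. With the red charge, and the rate constant carried to red by its activation energy, capture runs at 1.62 L mol⁻¹ h⁻¹ times c(starting material). That gives 78.3%: this is the capture chance, capture divided by capture plus escape.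

Conversion then runs at the feed times the chance. The liquid starts empty, so you take off a delay, one over the sum of both exits. You hold c(starting material) at its charge.

Flask: rate constant, capture chance, delay, part of the charge converted

teal: 0.39 L mol⁻¹ h⁻¹, 46.5%, 0.846 h, 13.3%

violet: 0.813 L mol⁻¹ h⁻¹, 64.3%, 0.565 h, 19.9%

red: 1.62 L mol⁻¹ h⁻¹, 78.3%, 0.344 h, 25.8%

Read the first column against the second. From teal to red the rate constant grows by a factor 4.15, but the chance grows by 1.68. In teal the molecule is captured about half the time. In red capture outruns escape, so the passage of gas into the liquid is the rate-limiting step.

Now read the last column. A chance of one gives 36.1% of the charge in 4.0 h, and each row stays below that. Starting material left is 86.7% in teal, 80.1% in violet and 74.2% in red. In teal the half-life of target by its forward step, 35 h, is longer than the run, so that step stays far from equilibrium there. For the ranking you still give the isomer of the product a generous score in each flask: 0.143, the equilibrium constant at the temperature of teal, times the converted part. The leaders are then starting material in teal, starting material in violet and starting material in red.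

The forecast also names starting material in teal, starting material in violet and starting material in red, with 87.2%, 81.3% and 75.5%. Its ground is a quick relaxation of the dissolved gas, “so gas transfer limits the rate”. It integrates that rate, while your table holds c(starting material) at its charge.

The flask gives starting material at 87.3% in teal, starting material at 81.1% in violet and starting material at 75.5% in red. At 4.00 h in red, dissolved gas is made 1.03 times faster than it is used up. Capture odds fall in step with c(starting material), so the 75% left in red brings the chance to 73.1%. That puts c(dissolved gas) at 0.0538 M, and the flask holds 0.0525 M.

Repeat red at 81 °C: the rate constant is 11.5 L mol⁻¹ h⁻¹, the chance 96.2% and the delay 0.0596 h, which leaves 65.8% of the starting material. That flask holds 66.3%.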